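## Retrosynthetic overview

1. Cembrane numbering: C1 ring-fusion CH, C3/C4 oxirane, C6=C7, C8 carbinol, C12 CHMe, C13 CHOAc, C14 CH–O; lactone C15 (α-carbon), C16 (C=O), C17 (=CH2). Target ⇐ 24 ⇐ 23: the oxirane (third ring) comes last, by reagent-controlled epoxidation of C3=C4, followed by O8-desilylation.
2. α-Methylene cis-lactone 23 ⇐ macrocyclic butenolide 19: hydride to C1 anti to the C14 side chain, C17 introduced at C15 as an iminium carbon, then amine elimination.
3. Key disconnection C13–C14: the 14-membered carbocycle (second ring) ⇐ acyclic ω-formyl 2-silyloxyfuran 17 by a vinylogous Mukaiyama aldol macrocyclization; the furan (first ring, bought as a butenolide) is the latent lactone.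
4. Enabling feature: C14 is the γ-carbon of the γ-butyrolactone ring O–C16(=O)–C15–C1–C14 and C13 is an exocyclic carbinol carbon. The lactone can therefore be carried as an achiral 2-silyloxyfuran nucleophilic at its C5 (= C14) and C13 as an aldehyde; the C12 methyl (Felkin) and the threo preference of this aldol give the all-syn C12–C13–C14 triad.
5. 17 ⇐ (2E,6E)-farnesyl acetate (C2–C13 and the three methyls; C12 by asymmetric hydrogenation, C8 by epoxidation/selenoxide transposition) + 4-bromofuran-2(5H)-one (C14, C1, C15, C16), joined at C1–C2 by Stille coupling.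

Key step: step 15

Remarks on the chemistry (assumptions):
- (2E,6E)-Farnesyl acetate is taken as the isomerically pure commercial material.
- The L-configured enantiomer of the fructose-derived ketone used in step 6 is taken as purchasable (otherwise it is made from L-sorbose); it is a catalyst and contributes no atoms.
- The sense of induction in step 4 is assumed to follow the tiglic acid precedent for Ru–H8-BINAP catalysts.

## Route

Step 1
Reactants: 1 (2E,6E)-farnesyl acetate
Product: 2 (2E,6E,10E)-12-hydroxy-3,7,11-trimethyldodeca-2,6,10-trien-1-yl acetate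
Conditions: SeO2 (0.1 equiv), salicylic acid (0.1 equiv), t-BuOOH (70% aq.), CH2Cl2, 20 °C
Reagents that add atoms: tert-butyl hydroperoxide, CC(C)(C)OO (terminal oxidant; the oxygen is relayed through SeO2, O=[Se]=O)
Why: SeO2-catalysed allylic oxidation (ene reaction, then [2,3]-sigmatropic shift) should be selective for the E-methyl of the terminal, most electron-rich olefin, the 2,3-olefin being deactivated by the allylic acetate; any over-oxidised enal converges in step 2.

Step 2
Reactants: 2 (2E,6E,10E)-12-hydroxy-3,7,11-trimethyldodeca-2,6,10-trien-1-yl acetate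
Product: 3 (2E,6E,10E)-3,7,11-trimethyl-12-oxododeca-2,6,10-trien-1-yl acetate
Conditions: PhI(OAc)2, TEMPO (2,2,6,6-tetramethylpiperidin-1-oxyl, 0.1 equiv), CH2Cl2, 20 °C
Reagents that add atoms: none
Why: Oxoammonium oxidation of the primary allylic alcohol should give the E-enal without touching the isolated olefins or the acetate.

Step 3
Reactants: 3 (2E,6E,10E)-3,7,11-trimethyl-12-oxododeca-2,6,10-trien-1-yl acetate
Product: 4 (2E,6E,10E)-12-acetoxy-2,6,10-trimethyldodeca-2,6,10-trienoic acid
Conditions: NaClO2, NaH2PO4, 2-methylbut-2-ene, t-BuOH/H2O, 0 → 20 °C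
Reagents that add atoms: sodium chlorite, [Na+].[O-]Cl=O
Why: Pinnick oxidation of the enal gives the tiglic-type E-acid, the excess 2-methylbut-2-ene protecting the trisubstituted olefins from HOCl.

Step 4
Reactants: 4 (2E,6E,10E)-12-acetoxy-2,6,10-trimethyldodeca-2,6,10-trienoic acid
Product: 5 (2S,6E,10E)-12-acetoxy-2,6,10-trimethyldodeca-6,10-dienoic acid
Conditions: H2 (4 atm), Ru(OAc)2[(S)-H8-BINAP] (0.5 mol%), MeOH, 20 °C
Reagents that add atoms: none
Why: Carboxylate-directed asymmetric hydrogenation reduces only the olefin that can chelate ruthenium through the acid and should set C12 as S, the sense known for (E)-2-methylalk-2-enoic acids with the (S)-ligand; the isolated olefins and the allylic acetate cannot bind in this way and stay.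

Step 5
Reactants: 5 (2S,6E,10E)-12-acetoxy-2,6,10-trimethyldodeca-6,10-dienoic acid
Product: 6 (2S,6E,10E)-12-acetoxy-N-methoxy-N,2,6,10-tetramethyldodeca-6,10-dienamide
Conditions: MeNH(OMe)·HCl, EDC·HCl, HOBt, i-Pr2NEt, CH2Cl2, 0 → 20 °C
Reagents that add atoms: N,O-dimethylhydroxylamine hydrochloride, CNOC.Cl
Why: Carbodiimide amidation gives the Weinreb amide, the masked C13 aldehyde, under conditions that should not epimerise the α-methyl centre.

Step 6
Reactants: 6 (2S,6E,10E)-12-acetoxy-N-methoxy-N,2,6,10-tetramethyldodeca-6,10-dienamide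
Product: 7 (2S,6S,7S,10E)-12-acetoxy-6,7-epoxy-N-methoxy-N,2,6,10-tetramethyldodec-10-enamide
Conditions: 1,2:4,5-di-O-isopropylidene-β-L-erythro-2,3-hexodiulo-2,6-pyranose (0.3 equiv), KHSO5 (as 2KHSO5·KHSO4·K2SO4), K2CO3, Bu4NHSO4, Na2B4O7/Na2EDTA buffer, MeCN/CH2(OMe)2/H2O, 0 °C
Reagents that add atoms: potassium peroxymonosulfate, [K+].[O-]S(=O)(=O)OO
Why: Shi epoxidation: the dioxirane of the L-configured ketone should attack the only electron-rich olefin (the 10,11-olefin is deactivated by the allylic acetate) in the spiro mode that gives the (S,S)-epoxide, the D-ketone being known to give (R,R)-epoxides from E-trisubstituted olefins; this fixes the future C8 carbinol configuration.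

Step 7
Reactants: 7 (2S,6S,7S,10E)-12-acetoxy-6,7-epoxy-N-methoxy-N,2,6,10-tetramethyldodec-10-enamide
Product: 9 (2S,6S,7E,10E)-12-acetoxy-6-hydroxy-N-methoxy-N,2,6,10-tetramethyldodeca-7,10-dienamide, via hydroxy selenide 8 (not isolated)
Conditions: (PhSe)2, NaBH4, EtOH, 0 → 25 °C; then THF, pyridine, 30% H2O2, 0 → 25 °C
Reagents that add atoms: none
Why: Epoxide-to-allylic-alcohol transposition: selenolate opens the oxirane at the secondary carbon (inversion there, tertiary C–O bond untouched) and the selenoxide syn-eliminates, which can only run away from the fully substituted carbinol carbon and should give the E-olefin (C6=C7 of the target) beside the (S)-tertiary alcohol (C8).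

Step 8
Reactants: 9 (2S,6S,7E,10E)-12-acetoxy-6-hydroxy-N-methoxy-N,2,6,10-tetramethyldodeca-7,10-dienamide
Product: 10 (2S,6S,7E,10E)-12-acetoxy-N-methoxy-N,2,6,10-tetramethyl-6-(triethylsilyloxy)dodeca-7,10-dienamide
Conditions: Et3SiOTf, 2,6-lutidine, CH2Cl2, −78 → 0 °C
Reagents that add atoms: triethylsilyl trifluoromethanesulfonate, CC[Si](CC)(CC)OS(=O)(=O)C(F)(F)F
Why: Silyl triflate silylation protects the tertiary allylic alcohol against the Lewis acid of the key step.

Step 9
Reactants: 10 (2S,6S,7E,10E)-12-acetoxy-N-methoxy-N,2,6,10-tetramethyl-6-(triethylsilyloxy)dodeca-7,10-dienamide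
Product: 11 (2S,6S,7E,10E)-12-hydroxy-N-methoxy-N,2,6,10-tetramethyl-6-(triethylsilyloxy)dodeca-7,10-dienamide
Conditions: K2CO3 (0.2 equiv), MeOH, 0 °C
Reagents that add atoms: none
Why: Base-catalysed transesterification removes the acetate while the Weinreb amide and the tertiary silyl ether stay.

Step 10
Reactants: 11 (2S,6S,7E,10E)-12-hydroxy-N-methoxy-N,2,6,10-tetramethyl-6-(triethylsilyloxy)dodeca-7,10-dienamide
Product: 12 (2S,6S,7E,10E)-12-bromo-N-methoxy-N,2,6,10-tetramethyl-6-(triethylsilyloxy)dodeca-7,10-dienamide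
Conditions: CBr4, PPh3, CH2Cl2, −20 °C
Reagents that add atoms: carbon tetrabromide, BrC(Br)(Br)Br
Why: Appel bromination of the primary allylic alcohol at low temperature should proceed by direct displacement without allylic transposition or loss of E geometry.

Step 11
Reactants: 13 4-bromofuran-2(5H)-one
Product: 14 4-(tributylstannyl)furan-2(5H)-one
Conditions: (Bu3Sn)2, Pd(PPh3)4 (5 mol%), 1,4-dioxane, 90 °C
Reagents that add atoms: hexabutylditin, CCCC[Sn](CCCC)(CCCC)[Sn](CCCC)(CCCC)CCCC
Why: Palladium-catalysed stannylation of the vinylogous acyl bromide (oxidative addition, transmetalation with the distannane, reductive elimination) gives the known β-stannyl butenolide.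

Step 12
Reactants: 12 (2S,6S,7E,10E)-12-bromo-N-methoxy-N,2,6,10-tetramethyl-6-(triethylsilyloxy)dodeca-7,10-dienamide; 14 4-(tributylstannyl)furan-2(5H)-one
Product: 15 (2S,6S,7E,10E)-N-methoxy-N,2,6,10-tetramethyl-12-(5-oxo-2,5-dihydrofuran-3-yl)-6-(triethylsilyloxy)dodeca-7,10-dienamide
Conditions: Pd2(dba)3 (2.5 mol%), AsPh3 (10 mol%), THF, 50 °C
Reagents that add atoms: none
Why: Stille coupling of the primary allylic bromide with the β-stannyl butenolide forms the C1–C2 bond at the unsubstituted allyl terminus and should keep the E geometry of the trisubstituted olefin.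

Step 13
Reactants: 15 (2S,6S,7E,10E)-N-methoxy-N,2,6,10-tetramethyl-12-(5-oxo-2,5-dihydrofuran-3-yl)-6-(triethylsilyloxy)dodeca-7,10-dienamide
Product: 16 (2S,6S,7E,10E)-N-methoxy-N,2,6,10-tetramethyl-6-(triethylsilyloxy)-12-[5-(triisopropylsilyloxy)furan-3-yl]dodeca-7,10-dienamide
Conditions: i-Pr3SiOTf, Et3N, CH2Cl2, 0 °C
Reagents that add atoms: triisopropylsilyl trifluoromethanesulfonate, CC(C)[Si](OS(=O)(=O)C(F)(F)F)(C(C)C)C(C)C
Why: Soft enolisation of the butenolide at its ring CH2 gives the aromatic 2-silyloxyfuran; the amide is not enolised under these conditions.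

Step 14
Reactants: 16 (2S,6S,7E,10E)-N-methoxy-N,2,6,10-tetramethyl-6-(triethylsilyloxy)-12-[5-(triisopropylsilyloxy)furan-3-yl]dodeca-7,10-dienamide
Product: 17 (2S,6S,7E,10E)-2,6,10-trimethyl-6-(triethylsilyloxy)-12-[5-(triisopropylsilyloxy)furan-3-yl]dodeca-7,10-dienal
Conditions: i-Bu2AlH, THF, −78 °C; aq. potassium sodium tartrate, 0 °C; used crude
Reagents that add atoms: none
Why: Weinreb amide reduction stops at the chelated hemiaminal and releases the aldehyde only on neutral work-up, so the α-methyl centre is not epimerised and the silyloxyfuran, which has no carbonyl group, is not touched.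

Step 15
Reactants: 17 (2S,6S,7E,10E)-2,6,10-trimethyl-6-(triethylsilyloxy)-12-[5-(triisopropylsilyloxy)furan-3-yl]dodeca-7,10-dienal
Product: 18 (3E,6E,8S,12S,13R,14R)-13-hydroxy-8-(triethylsilyloxy)-17-norcembra-1(15),3,6-trien-16,14-olide
Conditions: BF3·OEt2 (2.5 equiv), CH2Cl2 (0.001 M), −78 °C; aq. NaHCO3
Reagents that add atoms: none
Why: BF3 activates the C13 aldehyde and the electron-rich C5 of the 2-silyloxyfuran (C14, the γ-carbon of the latent lactone) attacks it through an open transition state, after which loss of the silyl group as i-Pr3SiF leaves the conjugated butenolide with a free C13 hydroxyl. The closest known reaction type is the BF3-promoted vinylogous Mukaiyama aldol addition of 2-silyloxyfurans to α-branched aliphatic aldehydes, run here intramolecularly in the manner of macrocyclizing Mukaiyama and vinylogous aldol reactions. The 14-membered carbocycle closes in a 14-exo-trig mode at the C13 carbonyl (endo with respect to the furan C4=C5 bond), and the furan becomes the lactone ring without a second ring closure. C13 is controlled by the C12 methyl centre through Felkin–Anh attack (12,13-syn) and C14 by the intrinsic threo (13,14-syn) preference of Lewis-acid-promoted silyloxyfuran aldol additions, which together should give the (13R,14R) all-syn triad. The step needs γ- over α-attack of the dienolate, secured by the larger frontier-orbital coefficient at furan C5 and by the conjugated butenolide that only γ-attack returns. It also needs cyclization over oligomerization, secured by the 0.001 M dilution and by the two E-olefins that stiffen the 12-atom tether; the acid-labile oxirane is deliberately absent and the tertiary allylic alcohol is masked at this stage.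

Step 16
Reactants: 18 (3E,6E,8S,12S,13R,14R)-13-hydroxy-8-(triethylsilyloxy)-17-norcembra-1(15),3,6-trien-16,14-olide
Product: 19 (3E,6E,8S,12S,13R,14R)-13-acetoxy-8-(triethylsilyloxy)-17-norcembra-1(15),3,6-trien-16,14-olide
Conditions: Ac2O, pyridine, DMAP (4-(dimethylamino)pyridine, cat.), CH2Cl2, 0 °C
Reagents that add atoms: acetic anhydride, CC(=O)OC(C)=O
Why: Acylation of the only free (secondary) hydroxyl installs the C13 acetate of the target under conditions too mild to deprotonate the butenolide γ-position.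

Step 17
Reactants: 19 (3E,6E,8S,12S,13R,14R)-13-acetoxy-8-(triethylsilyloxy)-17-norcembra-1(15),3,6-trien-16,14-olide
Product: 21 (1S,3E,6E,8S,12S,13R,14R,15R)-13-acetoxy-17-(dimethylamino)-8-(triethylsilyloxy)cembra-3,6-dien-16,14-olide, via silyl ketene acetal 20 (not isolated)
Conditions: Cu(OAc)2·H2O (5 mol%), 1,2-bis(diphenylphosphino)benzene (5 mol%), (EtO)2MeSiH, toluene, 0 → 20 °C; then [CH2=NMe2]I, CH2Cl2, 20 °C; aq. NaHCO3
Reagents that add atoms: N,N-dimethylmethyleneiminium iodide, C=[N+](C)C.[I-]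
Why: Copper hydride 1,4-hydrosilylation should deliver hydride to C1 from the butenolide face anti to the C13-bearing substituent on the neighbouring C14 (the face not covered by the macrocyclic chain), which sets the cis ring fusion (1S), and the silyl ketene acetal is then intercepted at C15 by the iminium salt in a Mukaiyama–Mannich reaction, the C15 configuration being of no consequence.

Step 18
Reactants: 21 (1S,3E,6E,8S,12S,13R,14R,15R)-13-acetoxy-17-(dimethylamino)-8-(triethylsilyloxy)cembra-3,6-dien-16,14-olide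
Product: 23 (1S,3E,6E,8S,12S,13R,14R)-13-acetoxy-8-(triethylsilyloxy)cembra-3,6,15(17)-trien-16,14-olide, via methiodide 22 (not isolated)
Conditions: MeI, THF, 20 °C; then NaHCO3, EtOAc/H2O, 20 °C
Reagents that add atoms: none
Why: N-Methylation and bicarbonate-induced E1cB (Hofmann-type) loss of trimethylamine give the exocyclic methylene under conditions that spare the acetate and leave C1 untouched.

Step 19
Reactants: 23 (1S,3E,6E,8S,12S,13R,14R)-13-acetoxy-8-(triethylsilyloxy)cembra-3,6,15(17)-trien-16,14-olide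
Product: 24 (1S,3R,4R,6E,8S,12S,13R,14R)-13-acetoxy-3,4-epoxy-8-(triethylsilyloxy)cembra-6,15(17)-dien-16,14-olide
Conditions: 1,2:4,5-di-O-isopropylidene-β-D-erythro-2,3-hexodiulo-2,6-pyranose (0.3 equiv), KHSO5 (as 2KHSO5·KHSO4·K2SO4), K2CO3, Bu4NHSO4, Na2B4O7/Na2EDTA buffer, MeCN/CH2(OMe)2/H2O, 0 °C
Reagents that add atoms: potassium peroxymonosulfate, [K+].[O-]S(=O)(=O)OO
Why: Shi epoxidation: the dioxirane of the D-configured ketone should attack the electron-rich E-trisubstituted C3=C4 olefin in the spiro mode that gives (R,R)-epoxides, whereas C6=C7 is shielded and deactivated by the adjacent silyloxy-bearing quaternary carbon and the methylene lactone is electron-poor.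

Step 20
Reactants: 24 (1S,3R,4R,6E,8S,12S,13R,14R)-13-acetoxy-3,4-epoxy-8-(triethylsilyloxy)cembra-6,15(17)-dien-16,14-olide
Product: 25 (1S,3R,4R,6E,8S,12S,13R,14R)-13-acetoxy-3,4-epoxy-8-hydroxycembra-6,15(17)-dien-16,14-olide (CNP0202356.4)
Conditions: Et3N·3HF, MeCN, 20 °C
Reagents that add atoms: none
Why: Fluoride cleavage of the tertiary triethylsilyl ether under nearly neutral conditions should neither open the trisubstituted oxirane nor add to the methylene lactone or cleave the acetate.

## Compound list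

1 | (2E,6E)-farnesyl acetate | CC(C)=CCC/C(C)=C/CC/C(C)=C/COC(C)=O | starting material
2 | (2E,6E,10E)-12-hydroxy-3,7,11-trimethyldodeca-2,6,10-trien-1-yl acetate | OC/C(C)=C/CC/C(C)=C/CC/C(C)=C/COC(C)=O | intermediate
3 | (2E,6E,10E)-3,7,11-trimethyl-12-oxododeca-2,6,10-trien-1-yl acetate | O=C/C(C)=C/CC/C(C)=C/CC/C(C)=C/COC(C)=O | intermediate
4 | (2E,6E,10E)-12-acetoxy-2,6,10-trimethyldodeca-2,6,10-trienoic acid | OC(=O)/C(C)=C/CC/C(C)=C/CC/C(C)=C/COC(C)=O | intermediate
5 | (2S,6E,10E)-12-acetoxy-2,6,10-trimethyldodeca-6,10-dienoic acid | OC(=O)[C@@H](C)CCC/C(C)=C/CC/C(C)=C/COC(C)=O | intermediate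
6 | (2S,6E,10E)-12-acetoxy-N-methoxy-N,2,6,10-tetramethyldodeca-6,10-dienamide | CON(C)C(=O)[C@@H](C)CCC/C(C)=C/CC/C(C)=C/COC(C)=O | intermediate
7 | (2S,6S,7S,10E)-12-acetoxy-6,7-epoxy-N-methoxy-N,2,6,10-tetramethyldodec-10-enamide | CON(C)C(=O)[C@@H](C)CCC[C@]1(C)O[C@H]1CC/C(C)=C/COC(C)=O | intermediate
8 | (2S,6S,7R,10E)-12-acetoxy-6-hydroxy-N-methoxy-N,2,6,10-tetramethyl-7-(phenylselanyl)dodec-10-enamide (hydroxy selenide) | CON(C)C(=O)[C@@H](C)CCC[C@](C)(O)[C@H]([Se]c1ccccc1)CC/C(C)=C/COC(C)=O | intermediate (not isolated)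
9 | (2S,6S,7E,10E)-12-acetoxy-6-hydroxy-N-methoxy-N,2,6,10-tetramethyldodeca-7,10-dienamide | CON(C)C(=O)[C@@H](C)CCC[C@](C)(O)/C=C/C/C(C)=C/COC(C)=O | intermediate
10 | (2S,6S,7E,10E)-12-acetoxy-N-methoxy-N,2,6,10-tetramethyl-6-(triethylsilyloxy)dodeca-7,10-dienamide | CON(C)C(=O)[C@@H](C)CCC[C@](C)(O[Si](CC)(CC)CC)/C=C/C/C(C)=C/COC(C)=O | intermediate
11 | (2S,6S,7E,10E)-12-hydroxy-N-methoxy-N,2,6,10-tetramethyl-6-(triethylsilyloxy)dodeca-7,10-dienamide | CON(C)C(=O)[C@@H](C)CCC[C@](C)(O[Si](CC)(CC)CC)/C=C/C/C(C)=C/CO | intermediate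
12 | (2S,6S,7E,10E)-12-bromo-N-methoxy-N,2,6,10-tetramethyl-6-(triethylsilyloxy)dodeca-7,10-dienamide | CON(C)C(=O)[C@@H](C)CCC[C@](C)(O[Si](CC)(CC)CC)/C=C/C/C(C)=C/CBr | intermediate
13 | 4-bromofuran-2(5H)-one | O=C1C=C(Br)CO1 | starting material
14 | 4-(tributylstannyl)furan-2(5H)-one | CCCC[Sn](CCCC)(CCCC)C1=CC(=O)OC1 | intermediate
15 | (2S,6S,7E,10E)-N-methoxy-N,2,6,10-tetramethyl-12-(5-oxo-2,5-dihydrofuran-3-yl)-6-(triethylsilyloxy)dodeca-7,10-dienamide | CON(C)C(=O)[C@@H](C)CCC[C@](C)(O[Si](CC)(CC)CC)/C=C/C/C(C)=C/CC1=CC(=O)OC1 | intermediate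
16 | (2S,6S,7E,10E)-N-methoxy-N,2,6,10-tetramethyl-6-(triethylsilyloxy)-12-[5-(triisopropylsilyloxy)furan-3-yl]dodeca-7,10-dienamide | CON(C)C(=O)[C@@H](C)CCC[C@](C)(O[Si](CC)(CC)CC)/C=C/C/C(C)=C/Cc1coc(O[Si](C(C)C)(C(C)C)C(C)C)c1 | intermediate
17 | (2S,6S,7E,10E)-2,6,10-trimethyl-6-(triethylsilyloxy)-12-[5-(triisopropylsilyloxy)furan-3-yl]dodeca-7,10-dienal | O=C[C@@H](C)CCC[C@](C)(O[Si](CC)(CC)CC)/C=C/C/C(C)=C/Cc1coc(O[Si](C(C)C)(C(C)C)C(C)C)c1 | intermediate
18 | (3E,6E,8S,12S,13R,14R)-13-hydroxy-8-(triethylsilyloxy)-17-norcembra-1(15),3,6-trien-16,14-olide (14-membered carbocycle fused at C1/C14 to a 2(5H)-furanone) | O=C1O[C@H]2[C@H](O)[C@@H](C)CCC[C@](C)(O[Si](CC)(CC)CC)/C=C/C/C(C)=C/CC2=C1 | intermediate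
19 | (3E,6E,8S,12S,13R,14R)-13-acetoxy-8-(triethylsilyloxy)-17-norcembra-1(15),3,6-trien-16,14-olide | O=C1O[C@H]2[C@H](OC(C)=O)[C@@H](C)CCC[C@](C)(O[Si](CC)(CC)CC)/C=C/C/C(C)=C/CC2=C1 | intermediate
20 | diethoxy(methyl)silyl ketene acetal of the (1S)-saturated lactone (C15=C16, O16–Si) | C1=C(O[Si](C)(OCC)OCC)O[C@H]2[C@H](OC(C)=O)[C@@H](C)CCC[C@](C)(O[Si](CC)(CC)CC)/C=C/C/C(C)=C/C[C@@H]12 | intermediate (not isolated)
21 | (1S,3E,6E,8S,12S,13R,14R,15R)-13-acetoxy-17-(dimethylamino)-8-(triethylsilyloxy)cembra-3,6-dien-16,14-olide | CN(C)C[C@@H]1C(=O)O[C@H]2[C@H](OC(C)=O)[C@@H](C)CCC[C@](C)(O[Si](CC)(CC)CC)/C=C/C/C(C)=C/C[C@@H]12 | intermediate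
22 | N-methyl ammonium iodide (methiodide) of 21 | C[N+](C)(C)C[C@@H]1C(=O)O[C@H]2[C@H](OC(C)=O)[C@@H](C)CCC[C@](C)(O[Si](CC)(CC)CC)/C=C/C/C(C)=C/C[C@@H]12.[I-] | intermediate (not isolated)
23 | (1S,3E,6E,8S,12S,13R,14R)-13-acetoxy-8-(triethylsilyloxy)cembra-3,6,15(17)-trien-16,14-olide | C=C1C(=O)O[C@H]2[C@H](OC(C)=O)[C@@H](C)CCC[C@](C)(O[Si](CC)(CC)CC)/C=C/C/C(C)=C/C[C@@H]12 | intermediate
24 | (1S,3R,4R,6E,8S,12S,13R,14R)-13-acetoxy-3,4-epoxy-8-(triethylsilyloxy)cembra-6,15(17)-dien-16,14-olide | C=C1C(=O)O[C@H]2[C@H](OC(C)=O)[C@@H](C)CCC[C@](C)(O[Si](CC)(CC)CC)/C=C/C[C@@]3(C)O[C@@H]3C[C@@H]12 | intermediate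
25 | (1S,3R,4R,6E,8S,12S,13R,14R)-13-acetoxy-3,4-epoxy-8-hydroxycembra-6,15(17)-dien-16,14-olide (CNP0202356.4) | C=C1C(=O)O[C@H]2[C@H](OC(C)=O)[C@@H](C)CCC[C@](C)(O)/C=C/C[C@@]3(C)O[C@@H]3C[C@@H]12 | target

## Step count and risks

Total step count: 20 (19 in the main line and 1 for stannane 14).
Longest linear sequence: 19 steps (steps 1–10 and 12–20).

Steps most likely to fail:

1. Step 15 (macrocyclization). What may go wrong: intermolecular aldol addition competing with ring closure, Lewis-acid ionisation of the tertiary allylic silyl ether, or erosion of the Felkin/threo preference in the macrocyclic transition state. Fallback, setting out from 17 and returning at 18: the furan silyl ether is cleaved with Bu4NF buffered with AcOH (THF, −78 °C) to the butenolide aldehyde F1. F1 is precomplexed with aluminium tris(2,6-diphenylphenoxide) (2.2 equiv, toluene, −78 °C) and treated slowly with lithium 2,2,6,6-tetramethylpiperidide in THF at 0.001 M. The bulky aluminium Lewis acid shields the aldehyde α-position, the base removes the ring γ-proton of the complexed lactone, and the aluminium dienolate adds through C14 to the complexed aldehyde. This is a direct vinylogous aldol macrocyclization with no silyl transfer and no protic or boron Lewis acid, and it gives 18.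

2. Step 17 (hydride addition and C17 introduction). What may go wrong: protodesilylation of the hindered silyl ketene acetal outrunning aminomethylation, or reduction of the iminium salt by residual copper hydride. Fallback, setting out from 19 and returning at 23: 19 is reduced as in step 17 to 20, which is hydroxymethylated instead (37% aq. formaldehyde, Yb(OTf)3 (10 mol%), THF, 20 °C; aldol reaction of the silyl ketene acetal in aqueous medium) to the α-hydroxymethyl lactone F2. F2 is converted with MsCl/Et3N (CH2Cl2, 0 °C) into the mesylate F3, and F3 is eliminated with DBU (CH2Cl2, 20 °C) to 23. The methylene is thus made by aldol/dehydration and not by Mannich/amine elimination.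

3. Step 19 (late epoxidation). What may go wrong: poor facial selectivity if the macrocycle conformation opposes the catalyst, competing oxidation of C6=C7, or base-induced damage to the methylene lactone in the buffered medium. Fallback, setting out from 23 and returning at 24: NBS in THF/H2O (0 °C) converts the most electron-rich olefin into the (3S,4R)-bromohydrin F4 (bromonium ion on the exposed face, water at the tertiary C4 from the opposite face). DBU (toluene, 20 °C) then closes F4 to 24 with inversion at C3. The oxirane oxygen so ends up on the face opposite to the one an electrophilic oxidant attacks directly, which is the remedy if direct oxygen transfer is substrate-controlled toward the wrong face, and the sequence avoids the basic aqueous oxidant.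

Further compounds
F1 | step 15 | (2S,6S,7E,10E)-2,6,10-trimethyl-12-(5-oxo-2,5-dihydrofuran-3-yl)-6-(triethylsilyloxy)dodeca-7,10-dienal | O=C[C@@H](C)CCC[C@](C)(O[Si](CC)(CC)CC)/C=C/C/C(C)=C/CC1=CC(=O)OC1
F2 | step 17 | (1S,3E,6E,8S,12S,13R,14R,15R)-13-acetoxy-17-hydroxy-8-(triethylsilyloxy)cembra-3,6-dien-16,14-olide | OC[C@@H]1C(=O)O[C@H]2[C@H](OC(C)=O)[C@@H](C)CCC[C@](C)(O[Si](CC)(CC)CC)/C=C/C/C(C)=C/C[C@@H]12
F3 | step 17 | (1S,3E,6E,8S,12S,13R,14R,15R)-13-acetoxy-17-(methanesulfonyloxy)-8-(triethylsilyloxy)cembra-3,6-dien-16,14-olide | CS(=O)(=O)OC[C@@H]1C(=O)O[C@H]2[C@H](OC(C)=O)[C@@H](C)CCC[C@](C)(O[Si](CC)(CC)CC)/C=C/C/C(C)=C/C[C@@H]12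
F4 | step 19 | (1S,3S,4R,6E,8S,12S,13R,14R)-13-acetoxy-3-bromo-4-hydroxy-8-(triethylsilyloxy)cembra-6,15(17)-dien-16,14-olide | C=C1C(=O)O[C@H]2[C@H](OC(C)=O)[C@@H](C)CCC[C@](C)(O[Si](CC)(CC)CC)/C=C/C[C@@](C)(O)[C@@H](Br)C[C@@H]12
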